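## The problem

The target 19 is a single carbocycle: a cyclohexa-1,3-diene (C1 to C4) whose C1 carries the benzoyloxymethyl carbon C7, followed by two adjacent sp3 carbons, C5 (benzoate) and C6 (free hydroxyl), which are trans and both R. It is an ester of an arene trans-dihydrodiol, so it lies one ionisation, elimination or hydride abstraction away from a benzene ring. Strong acid, oxidants and heat are therefore to be kept away once the diene exists. The two stereocentres are contiguous and have nothing else to control, so they are best brought in together, before the ring is made, from a chiral-pool diol. Three oxygens must end up differentiated: O7 and O5 acylated and O6 free, although O6 is the most hindered; the benzoates can shift between O5 and O6 under base and, being allylic, are ionised by low-valent metals. The ring has one bond whose formation creates no stereocentre: C2–C3, the single bond between two alkene carbons of the diene. Each of these carbons is the far end of a cis alkene whose near end (C1 or C4) is attached to the C6–C5 pair, so an open chain C2=C1–C6–C5–C4=C3 with a halogen on C2 and on C3 holds everything needed, and ring closure becomes a union of two sp2 carbons of like polarity.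

## Retrosynthesis

**19 back to 15 (O–acyl and O–Si bonds only).** The free hydroxyl of 19 is traced to the tert-butyldimethylsilyl ether 18, the two benzoates to diol 16 and benzoyl chloride 17, and 16 to the tris-silyl diene 15. Esters cannot be present when low-valent nickel closes the ring, so they come last. Silyl ethers are preferred to benzyl-type ethers because their removal needs neither a quinone oxidant nor a Lewis acid on the dihydroarene. Two triethylsilyl groups (O5, O7) beside one tert-butyldimethylsilyl group (O6) give a graded lability. The forward steps must cleave two groups selectively, acylate, and remove the last silyl group without a basic alkoxide next to the C5 benzoate.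

**15 back to 14 (C2–C3).** Cutting the diene single bond gives the open-chain (1Z,5Z)-diiodide 14. Every other ring bond is a worse cut: C5–C6, C1–C6 or C4–C5 would each create a stereocentre during ring closure, and C1=C2 or C3=C4 would need a metathesis on a conjugated triene. The precursor 14 is acyclic and carries both stereocentres untouched. The forward reaction must join two alkenyl iodides reductively with retention of both alkene geometries and must favour the ring over oligomers.

**14 back to 10 (C3–H, C3–I and O–Si bonds).** The disubstituted (Z)-iodoalkene of 14 comes from cis-hydrogenation of the iodoalkyne 13. The silyl groups are then removed in turn (12, then 11), and the C3 iodine is removed to give the terminal alkyne of diol 10. An alkyne at C3≡C4 is chosen over an aldehyde at C4 (the olefination alternative) because it survives organomagnesium chemistry unprotected and never places a carbonyl next to the C5 stereocentre. The forward steps need a primary-selective silylation and a chemoselective reduction that leaves the trisubstituted iodoalkene alone.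

**10 back to 6 and 7 (C1–C7 and C2–I).** The trisubstituted iodoalkene with its hydroxymethyl branch is cut at C1–C7 and C2–I. This leads to the propargylic alcohol 6 and the one-carbon silane 7, joined through the chelated alkenylmagnesium 8 and the allylic silane 9. The C6 hydroxyl is the control element: as its alkoxide it holds magnesium on C2, so carbon is delivered to C1 from the opposite face and iodine ends up cis to C6, as ring closure requires. No other cut of this alkene fixes its geometry so directly. The forward reaction needs a free C6 hydroxyl, no electrophilic group elsewhere, and a C–Si to C–O oxidation that spares the C5 silyl ether.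

**6 back to 1 and 2 (O–Si, the acetal, and both C≡C bonds).** Mono-ether 6 comes from the C2-symmetric diynediol 5, this from acetonide 4, and 4 from the D-tartrate-derived diester 1 by way of dialdehyde 3, each formyl carbon gaining one carbon from 2. Symmetry removes the differentiation problem: the two hydroxyls of 5 are homotopic, so any mono-silyl ether is the same compound, and the silylated oxygen becomes O5 and the free one O6 by definition. The (4S,5S) diester 1 maps onto (5R,6R) of 19, and both stereocentres are bought. The forward sequence needs an ester-to-alkyne conversion that does not epimerise the α-alkoxy aldehyde stage.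

## Roads not taken

Alternative 1: The ring would be cut into three two-carbon pieces (bonds C1–C6, C2–C3 and C4–C5). A cationic monovalent rhodium–bisphosphine catalyst would join the silicon-tethered enyne A1 with acetylene A2 in a [2+2+2] cycloaddition to give the bicyclic silyl ether A3, with the C5 benzoate already in place. Its merits are large: three ring bonds and both stereocentres in one step, and only desilylation and a primary benzoylation afterwards, for perhaps half the step count of the chosen plan. Its weak points lie in A1. The alkene partner is an (E)-enediol derivative, a silyl enol ether carrying an acyloxy group, which is electronically and sterically unlike the simple alkenes that take part in such cycloadditions. The Si–O–vinyl tether is hydrolytically fragile. A2 competes by self-trimerisation. Enantioselection rests entirely on an untested ligand–substrate match. In step economy this road is clearly better; the chosen plan sets against it stereocentres taken from the chiral pool and a ring closure (14 to 15) that creates no stereocentre and uses a known reaction class.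

Alternative 2: D-Glucal A4 would supply C5 and C6. It would be converted into the vinyl glycal A5, and a thermal [3,3] shift at about 240 °C would break the ring C–O bond and form C1–C2, giving the cyclohexene carbaldehyde A6. The merits match the chosen plan in one respect and exceed it in another: stereochemistry comes from the chiral pool, and the key step needs no metal. The weak points follow from what A6 lacks. The C1=C2 double bond must still be introduced next to an aldehyde that has a silyloxy leaving group in the β position (C6), an arrangement prone to elimination and then aromatisation. The rearrangement temperature is harsh for the same reason. The benzyl-type ether on O5 must later be removed from a diene. Step count would be similar to the chosen plan. The chosen plan sets against it a diene formed in its final position in one mild step, with no carbonyl ever conjugated to the ring.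

Alternative 3: The ring would be cut at C5–C6 and C1–C2. A diarylprolinol silyl ether catalyst would turn (E)-4-(benzoyloxy)but-2-enal A7 into a dienamine whose terminal carbon adds to C6 of (E)-3-(triisopropylsilyloxy)acrolein A8; closure of C1 on C2 and loss of the amine would give the dienal A9. This is the shortest road by far: two small achiral components, catalytic asymmetric formation of both stereocentres, and the benzoate in place, with only reduction, benzoylation and desilylation to follow. Its weak points are mechanistic. The accepting carbon of A8 carries an oxygen donor and is a poor electrophile. A7 and A8 can each act as nucleophile or electrophile, so self-condensation competes. The trans relationship and the enantioselectivity are untested for this pairing. The amine that forms A9 can also convert it into a cross-conjugated trienamine that expels the benzoate and aromatises. If it worked it would be superior in every count; the chosen plan sets against it only reliability, with each bond made by a precedented reaction type and the sensitive dihydroarene appearing once, without a formyl group attached.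

Key step: step 9

Remark on the chemistry: compounds 1, 2, 7 and 17 are taken as purchased; intermediate 9 is written as the open isopropoxysilane, although it may close onto O6 with loss of 2-propanol, and either form should give 10 on oxidation.

Step 1
Reactants: 1 dimethyl (4S,5S)-2,2-dimethyl-1,3-dioxolane-4,5-dicarboxylate; 2 dimethyl (1-diazo-2-oxopropyl)phosphonate
Product: 4 (4R,5R)-4,5-diethynyl-2,2-dimethyl-1,3-dioxolane, via dialdehyde 3 (not isolated)
Conditions: i-Bu2AlH (2.3 equiv), CH2Cl2, −78 °C; then MeOH, 2 (2.6 equiv), K2CO3, −78 °C → rt
Reagents that add atoms: none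
Why: One-pot ester reduction and Ohira–Bestmann alkynylation: the hydride stops at the aluminium hemiacetal at −78 °C, methanol releases dialdehyde 3, and the diazophosphonate anion formed from 2 turns each formyl group into a terminal alkyne. The trans-dioxolane stereocentres are not involved, and carbonate in methanol is mild enough for α-alkoxy aldehydes of this type.

Step 2
Reactants: 4 (4R,5R)-4,5-diethynyl-2,2-dimethyl-1,3-dioxolane
Product: 5 (3R,4R)-hexa-1,5-diyne-3,4-diol
Conditions: 2 M aq. HCl, THF, 50 °C
Reagents that add atoms: none
Why: Acid-catalysed acetal hydrolysis; the stereocentres carry no leaving group under these conditions and are unchanged.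

Step 3
Reactants: 5 (3R,4R)-hexa-1,5-diyne-3,4-diol
Product: 6 (3R,4R)-4-[(triethylsilyl)oxy]hexa-1,5-diyn-3-ol
Conditions: Et3SiCl (1.0 equiv), imidazole, CH2Cl2/DMF, −40 → 0 °C
Reagents that add atoms: chlorotriethylsilane (CC[Si](Cl)(CC)CC)
Why: Monosilylation of a C2-symmetric diol: the hydroxyls are homotopic, so only one mono-ether exists, and the second silylation is slowed by the neighbouring silyloxy group. A 1,2-silyl shift would regenerate the same compound.

Step 4
Reactants: 6 (3R,4R)-4-[(triethylsilyl)oxy]hexa-1,5-diyn-3-ol; 7 (chloromethyl)(isopropoxy)dimethylsilane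
Product: 10 (2Z,3R,4R)-2-(iodomethylidene)-4-[(triethylsilyl)oxy]hex-5-yne-1,3-diol, via chelated alkenylmagnesium alkoxide 8 (not isolated), via allylic isopropoxysilane 9 (not isolated)
Conditions: 7, Mg, THF, reflux; then 6, CuI (20 mol%), THF, 0 °C → rt; I2, −30 → 0 °C; aqueous work-up; then 30% H2O2, KHCO3, THF/MeOH, rt
Reagents that add atoms: iodine (II); hydrogen peroxide (OO)
Why: Copper-catalysed hydroxyl-directed anti-carbomagnesiation of a propargylic alcohol: the C6 alkoxide holds magnesium on C2 in the five-membered chelate 8, so the silylmethyl group is delivered to C1 and iodine then replaces magnesium with retention, cis to C6. Tamao oxidation of the alkoxysilane 9 converts C–Si into C–OH with retention and without allylic shift, and the alkoxy group on silicon lets it run without fluoride, which spares the C5 silyl ether. No stereocentre is formed.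

Step 5
Reactants: 10 (2Z,3R,4R)-2-(iodomethylidene)-4-[(triethylsilyl)oxy]hex-5-yne-1,3-diol
Product: 11 (2Z,3R,4R)-6-iodo-2-(iodomethylidene)-4-[(triethylsilyl)oxy]hex-5-yne-1,3-diol
Conditions: N-iodosuccinimide (1.2 equiv), AgNO3 (10 mol%), acetone, rt, dark
Reagents that add atoms: N-iodosuccinimide (O=C1CCC(=O)N1I)
Why: Silver-catalysed electrophilic iodination of a terminal alkyne through the silver acetylide, which tolerates free hydroxyls and the iodoalkene. Placed here, it also brings to one compound any material already iodinated at C3 by the iodine quench of step 4.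

Step 6
Reactants: 11 (2Z,3R,4R)-6-iodo-2-(iodomethylidene)-4-[(triethylsilyl)oxy]hex-5-yne-1,3-diol
Product: 12 (1Z,3R,4R)-1,6-diiodo-4-[(triethylsilyl)oxy]-2-{[(triethylsilyl)oxy]methyl}hex-1-en-5-yn-3-ol
Conditions: Et3SiCl (1.05 equiv), imidazole, CH2Cl2, −78 → −40 °C
Reagents that add atoms: chlorotriethylsilane (CC[Si](Cl)(CC)CC)
Why: Kinetic silylation of the primary allylic hydroxyl; the C6 hydroxyl is secondary and flanked by the C5 silyloxy carbon and the trisubstituted alkene, so it should react much more slowly.

Step 7
Reactants: 12 (1Z,3R,4R)-1,6-diiodo-4-[(triethylsilyl)oxy]-2-{[(triethylsilyl)oxy]methyl}hex-1-en-5-yn-3-ol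
Product: 13 (1Z,3R,4R)-3-[(tert-butyldimethylsilyl)oxy]-1,6-diiodo-4-[(triethylsilyl)oxy]-2-{[(triethylsilyl)oxy]methyl}hex-1-en-5-yne
Conditions: t-BuMe2SiOTf (1.5 equiv), 2,6-lutidine, CH2Cl2, −78 → 0 °C
Reagents that add atoms: tert-butyldimethylsilyl trifluoromethanesulfonate (CC(C)(C)[Si](C)(C)OS(=O)(=O)C(F)(F)F)
Why: Silyl triflate silylation, the standard method for hindered secondary alcohols; it puts the most robust silyl group on the oxygen that must be freed last.

Step 8
Reactants: 13 (1Z,3R,4R)-3-[(tert-butyldimethylsilyl)oxy]-1,6-diiodo-4-[(triethylsilyl)oxy]-2-{[(triethylsilyl)oxy]methyl}hex-1-en-5-yne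
Product: 14 (1Z,3R,4R,5Z)-3-[(tert-butyldimethylsilyl)oxy]-1,6-diiodo-4-[(triethylsilyl)oxy]-2-{[(triethylsilyl)oxy]methyl}hexa-1,5-diene
Conditions: 2-nitrobenzenesulfonyl hydrazide (3 equiv), Et3N, THF/i-PrOH, rt, dark
Reagents that add atoms: none
Why: Diimide reduction of a 1-iodoalkyne: concerted syn transfer of two hydrogens gives the (Z)-iodoalkene. The trisubstituted iodoalkene and the product are much poorer diimide acceptors than the iodoalkyne.

Step 9
Reactants: 14 (1Z,3R,4R,5Z)-3-[(tert-butyldimethylsilyl)oxy]-1,6-diiodo-4-[(triethylsilyl)oxy]-2-{[(triethylsilyl)oxy]methyl}hexa-1,5-diene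
Product: 15 (5R,6R)-6-[(tert-butyldimethylsilyl)oxy]-5-[(triethylsilyl)oxy]-1-{[(triethylsilyl)oxy]methyl}cyclohexa-1,3-diene
Conditions: Ni(cod)2 (2.5 equiv), PPh3 (5 equiv), DMF, 45 °C, slow addition of 14 (final 0.005 M)
Reagents that add atoms: none
Why: Ni(cod)2 and PPh3 give a phosphine-ligated zerovalent nickel that inserts into a C–I bond of 14 with retention, most readily at the less hindered C3, to form a (Z)-alkenyl divalent nickel iodide. The second C–I bond, held within reach by the two cis alkenes, is then activated at the same metal (probably after one-electron reduction to monovalent nickel, giving a trivalent dialkenylnickel), and reductive elimination joins C2 to C3 and leaves NiI2. The closest known reaction type is the reductive homocoupling of alkenyl halides by stoichiometric zerovalent nickel, which keeps alkene geometry and has been used to close rings. The six-membered ring closes by C(sp2)–C(sp2) reductive elimination from a seven-membered nickelacycle, so both double bonds end up in the ring as the cis,cis-1,3-diene. No stereocentre is formed, and C5 and C6 are spectators because they carry silyl ethers, which zerovalent nickel does not ionise, and no acidic hydrogen. The step needs cyclisation to win over oligomerisation and over protonolysis of the alkenylnickel; the Z geometry at both alkenes, slow addition to high dilution and a dry aprotic medium should secure this. The preference of the two bulky silyloxy groups on C5 and C6 to lie anti places C4 and C1 gauche, which pre-organises the chain for closure to the trans product.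

Step 10
Reactants: 15 (5R,6R)-6-[(tert-butyldimethylsilyl)oxy]-5-[(triethylsilyl)oxy]-1-{[(triethylsilyl)oxy]methyl}cyclohexa-1,3-diene
Product: 16 (1R,6R)-6-[(tert-butyldimethylsilyl)oxy]-5-(hydroxymethyl)cyclohexa-2,4-dien-1-ol
Conditions: PPTS (0.2 equiv), MeOH/CH2Cl2, 0 °C → rt
Reagents that add atoms: none
Why: Mild acid-catalysed methanolysis removes primary and secondary triethylsilyl ethers far faster than a hindered secondary tert-butyldimethylsilyl ether. Trans-dihydrodiol derivatives lack the aligned C–H that makes their cis isomers acid-labile, so the diene should survive this weak acid.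

Step 11
Reactants: 16 (1R,6R)-6-[(tert-butyldimethylsilyl)oxy]-5-(hydroxymethyl)cyclohexa-2,4-dien-1-ol; 17 benzoyl chloride
Product: 18 [(5R,6R)-5-(benzoyloxy)-6-[(tert-butyldimethylsilyl)oxy]cyclohexa-1,3-dien-1-yl]methyl benzoate
Conditions: 17 (2.5 equiv), pyridine, DMAP (cat.), CH2Cl2, 0 °C
Reagents that add atoms: none
Why: Nucleophile-catalysed acylation of the two free hydroxyls; O6 is blocked, so no regiochemical question arises and no alkoxide is formed.

Step 12
Reactants: 18 [(5R,6R)-5-(benzoyloxy)-6-[(tert-butyldimethylsilyl)oxy]cyclohexa-1,3-dien-1-yl]methyl benzoate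
Product: 19 [(5R,6R)-5-(benzoyloxy)-6-hydroxycyclohexa-1,3-dien-1-yl]methyl benzoate
Conditions: HF·pyridine, pyridine, THF, 0 °C → rt
Reagents that add atoms: none
Why: Fluoride-mediated desilylation in a buffered, weakly acidic medium: the hydroxyl is released as the alcohol and not as an alkoxide, which should suppress the 1,2-benzoyl shift from O5 to O6, and the conditions are too mild to ionise the dienylic esters.

## Compound list

1 | dimethyl (4S,5S)-2,2-dimethyl-1,3-dioxolane-4,5-dicarboxylate (dimethyl 2,3-O-isopropylidene-D-tartrate) | COC(=O)[C@H]1OC(C)(C)O[C@@H]1C(=O)OC | starting material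
2 | dimethyl (1-diazo-2-oxopropyl)phosphonate | CC(=O)C(=[N+]=[N-])P(=O)(OC)OC | starting material
3 | (4S,5S)-2,2-dimethyl-1,3-dioxolane-4,5-dicarbaldehyde | O=C[C@H]1OC(C)(C)O[C@@H]1C=O | intermediate
4 | (4R,5R)-4,5-diethynyl-2,2-dimethyl-1,3-dioxolane | C#C[C@H]1OC(C)(C)O[C@@H]1C#C | intermediate
5 | (3R,4R)-hexa-1,5-diyne-3,4-diol | C#C[C@@H](O)[C@@H](C#C)O | intermediate
6 | (3R,4R)-4-[(triethylsilyl)oxy]hexa-1,5-diyn-3-ol | C#C[C@@H](O[Si](CC)(CC)CC)[C@@H](C#C)O | intermediate
7 | (chloromethyl)(isopropoxy)dimethylsilane | CC(C)O[Si](C)(C)CCl | starting material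
8 | (5R)-4-{[dimethyl(propan-2-yloxy)silyl]methyl}-5-[(1R)-1-[(triethylsilyl)oxy]prop-2-yn-1-yl]-2,5-dihydro-1,2-oxamagnesole (chelated alkenylmagnesium alkoxide) | C#C[C@@H](O[Si](CC)(CC)CC)[C@@H]1O[Mg]C=C1C[Si](C)(C)OC(C)C | intermediate
9 | (1E,3R,4R)-2-{[dimethyl(propan-2-yloxy)silyl]methyl}-1-iodo-4-[(triethylsilyl)oxy]hex-1-en-5-yn-3-ol | C#C[C@@H](O[Si](CC)(CC)CC)[C@@H](/C(C[Si](C)(C)OC(C)C)=C\I)O | intermediate
10 | (2Z,3R,4R)-2-(iodomethylidene)-4-[(triethylsilyl)oxy]hex-5-yne-1,3-diol | C#C[C@@H](O[Si](CC)(CC)CC)[C@@H](/C(CO)=C\I)O | intermediate
11 | (2Z,3R,4R)-6-iodo-2-(iodomethylidene)-4-[(triethylsilyl)oxy]hex-5-yne-1,3-diol | IC#C[C@@H](O[Si](CC)(CC)CC)[C@@H](/C(CO)=C\I)O | intermediate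
12 | (1Z,3R,4R)-1,6-diiodo-4-[(triethylsilyl)oxy]-2-{[(triethylsilyl)oxy]methyl}hex-1-en-5-yn-3-ol | IC#C[C@@H](O[Si](CC)(CC)CC)[C@@H](/C(CO[Si](CC)(CC)CC)=C\I)O | intermediate
13 | (1Z,3R,4R)-3-[(tert-butyldimethylsilyl)oxy]-1,6-diiodo-4-[(triethylsilyl)oxy]-2-{[(triethylsilyl)oxy]methyl}hex-1-en-5-yne | IC#C[C@@H](O[Si](CC)(CC)CC)[C@@H](/C(CO[Si](CC)(CC)CC)=C\I)O[Si](C)(C)C(C)(C)C | intermediate
14 | (1Z,3R,4R,5Z)-3-[(tert-butyldimethylsilyl)oxy]-1,6-diiodo-4-[(triethylsilyl)oxy]-2-{[(triethylsilyl)oxy]methyl}hexa-1,5-diene | I/C=C\[C@@H](O[Si](CC)(CC)CC)[C@@H](/C(CO[Si](CC)(CC)CC)=C\I)O[Si](C)(C)C(C)(C)C | intermediate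
15 | (5R,6R)-6-[(tert-butyldimethylsilyl)oxy]-5-[(triethylsilyl)oxy]-1-{[(triethylsilyl)oxy]methyl}cyclohexa-1,3-diene | CC[Si](CC)(CC)OCC1=CC=C[C@@H](O[Si](CC)(CC)CC)[C@@H]1O[Si](C)(C)C(C)(C)C | intermediate
16 | (1R,6R)-6-[(tert-butyldimethylsilyl)oxy]-5-(hydroxymethyl)cyclohexa-2,4-dien-1-ol | OCC1=CC=C[C@@H](O)[C@@H]1O[Si](C)(C)C(C)(C)C | intermediate
17 | benzoyl chloride | O=C(Cl)c1ccccc1 | starting material
18 | [(5R,6R)-5-(benzoyloxy)-6-[(tert-butyldimethylsilyl)oxy]cyclohexa-1,3-dien-1-yl]methyl benzoate | O=C(OCC1=CC=C[C@@H](OC(=O)c2ccccc2)[C@@H]1O[Si](C)(C)C(C)(C)C)c1ccccc1 | intermediate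
19 | [(5R,6R)-5-(benzoyloxy)-6-hydroxycyclohexa-1,3-dien-1-yl]methyl benzoate | O=C(OCC1=CC=C[C@@H](OC(=O)c2ccccc2)[C@@H]1O)c1ccccc1 | target

## Step count and least certain steps

Total step count: 12. Longest linear sequence: 12 steps (1 to 19).

**Step 9 (key step).** Ring closure may lose to intermolecular coupling or to protonolysis of the alkenylnickel, and the disubstituted alkenylnickel may isomerise from Z to E before the second, more crowded C–I bond at C2 engages; either process removes material. The fallback sets out from 14 and uses a stannylative cyclisation under zerovalent palladium catalysis (Stille–Kelly reaction; Me3SnSnMe3, Pd(PPh3)4, toluene, 100 °C). The less hindered C3–I bond is converted in the flask into trimethyl[(1Z,3R,4R,5Z)-4-[(tert-butyldimethylsilyl)oxy]-6-iodo-3-[(triethylsilyl)oxy]-5-{[(triethylsilyl)oxy]methyl}hexa-1,5-dien-1-yl]stannane F1, which couples with the remaining C2–I bond and comes back to the route at 15.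

**Step 4.** Deprotonation of the acetylenic C–H by the weakly nucleophilic silylmethyl Grignard reagent may outrun carbometalation, since a magnesium acetylide does not add. The C5 triethylsilyl group may also be lost or shifted to O6 during the basic peroxide oxidation. The fallback sets out from 6 and uses the same copper-catalysed directed addition with the more reactive vinylmagnesium bromide, followed by iodine, to give (3Z,4R,5R)-3-(iodomethylidene)-5-[(triethylsilyl)oxy]hept-1-en-6-yn-4-ol F2. Cleavage of its terminal vinyl group (Lemieux–Johnson oxidation; OsO4 cat., NaIO4) gives (2E,3R,4R)-3-hydroxy-2-(iodomethylidene)-4-[(triethylsilyl)oxy]hex-5-ynal F3, and Luche reduction (NaBH4, CeCl3·7H2O) comes back at 10 without any silicon oxidation.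

**Step 3.** Silylation may run on to the bis-ether while diol remains, because the rate difference between first and second silylation is modest for a small silyl group. The fallback sets out from 5: heating with Bu2SnO in toluene gives (4R,5R)-2,2-dibutyl-4,5-diethynyl-1,3,2-dioxastannolane F4, in which one tin-bound oxygen is silylated by Et3SiCl and the second is then deactivated, coming back at 6.

**Step 8.** Diimide is generated in bursts and disproportionates, so conversion may stall or the reduction may go on to the saturated iodide. The fallback sets out from 13: syn-hydroboration with dicyclohexylborane places boron on the iodine-bearing carbon to give dicyclohexyl[(1Z,3R,4R,5Z)-4-[(tert-butyldimethylsilyl)oxy]-1,6-diiodo-3-[(triethylsilyl)oxy]-5-{[(triethylsilyl)oxy]methyl}hexa-1,5-dien-1-yl]borane F5, and protonolysis of the C–B bond with acetic acid (retention) comes back at 14.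

**Step 12.** Cleavage of the hindered C6 silyl ether is slow, and during it the C5 benzoyl group may shift to the freed O6 or the dienylic ester may eliminate toward an arene. The fallback sets out from 15: removal of all three silyl groups (HF·pyridine, THF) gives (1R,2R)-3-(hydroxymethyl)cyclohexa-3,5-diene-1,2-diol F6. Acylation with two equivalents of 17 (2,4,6-collidine, CH2Cl2, −40 °C) at the primary and the less hindered C5 hydroxyl comes back at 19. This removes the migration risk at the price of a regioselectivity question.

## Further compounds

F1 | step 9 | trimethyl[(1Z,3R,4R,5Z)-4-[(tert-butyldimethylsilyl)oxy]-6-iodo-3-[(triethylsilyl)oxy]-5-{[(triethylsilyl)oxy]methyl}hexa-1,5-dien-1-yl]stannane | C[Sn](C)(C)/C=C\[C@@H](O[Si](CC)(CC)CC)[C@@H](/C(CO[Si](CC)(CC)CC)=C\I)O[Si](C)(C)C(C)(C)C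
F2 | step 4 | (3Z,4R,5R)-3-(iodomethylidene)-5-[(triethylsilyl)oxy]hept-1-en-6-yn-4-ol | C#C[C@@H](O[Si](CC)(CC)CC)[C@@H](/C(C=C)=C\I)O
F3 | step 4 | (2E,3R,4R)-3-hydroxy-2-(iodomethylidene)-4-[(triethylsilyl)oxy]hex-5-ynal | C#C[C@@H](O[Si](CC)(CC)CC)[C@@H](/C(C=O)=C\I)O
F4 | step 3 | (4R,5R)-2,2-dibutyl-4,5-diethynyl-1,3,2-dioxastannolane | C#C[C@H]1O[Sn](CCCC)(CCCC)O[C@@H]1C#C
F5 | step 8 | dicyclohexyl[(1Z,3R,4R,5Z)-4-[(tert-butyldimethylsilyl)oxy]-1,6-diiodo-3-[(triethylsilyl)oxy]-5-{[(triethylsilyl)oxy]methyl}hexa-1,5-dien-1-yl]borane | I/C(B(C1CCCCC1)C1CCCCC1)=C\[C@@H](O[Si](CC)(CC)CC)[C@@H](/C(CO[Si](CC)(CC)CC)=C\I)O[Si](C)(C)C(C)(C)C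
F6 | step 12 | (1R,2R)-3-(hydroxymethyl)cyclohexa-3,5-diene-1,2-diol | OCC1=CC=C[C@@H](O)[C@@H]1O
A1 | alternative 1 | (E)-2-({diisopropyl[(prop-2-yn-1-yl)oxy]silyl}oxy)ethenyl benzoate | C#CCO[Si](C(C)C)(C(C)C)O/C=C/OC(=O)c1ccccc1
A2 | alternative 1 | acetylene | C#C
A3 | alternative 1 | (8R,8aR)-2,2-diisopropyl-8,8a-dihydro-4H-benzo[d][1,3,2]dioxasilin-8-yl benzoate | CC(C)[Si]1(C(C)C)OCC2=CC=C[C@@H](OC(=O)c3ccccc3)[C@@H]2O1
A4 | alternative 2 | D-glucal, (2R,3S,4R)-2-(hydroxymethyl)-3,4-dihydro-2H-pyran-3,4-diol | C1=CO[C@@H]([C@H]([C@@H]1O)O)CO
A5 | alternative 2 | (2R,3R,4R)-2-ethenyl-3-[(4-methoxybenzyl)oxy]-4-[(triisopropylsilyl)oxy]-3,4-dihydro-2H-pyran | C1=CO[C@@H]([C@H]([C@@H]1O[Si](C(C)C)(C(C)C)C(C)C)OCc2ccc(OC)cc2)C=C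
A6 | alternative 2 | (1S,5R,6R)-5-[(4-methoxybenzyl)oxy]-6-[(triisopropylsilyl)oxy]cyclohex-3-ene-1-carbaldehyde | O=C[C@H]1CC=C[C@@H](OCc2ccc(OC)cc2)[C@@H]1O[Si](C(C)C)(C(C)C)C(C)C
A7 | alternative 3 | (E)-4-oxobut-2-en-1-yl benzoate, (E)-4-(benzoyloxy)but-2-enal | O=C/C=C/COC(=O)c1ccccc1
A8 | alternative 3 | (E)-3-[(triisopropylsilyl)oxy]prop-2-enal | O=C/C=C/O[Si](C(C)C)(C(C)C)C(C)C
A9 | alternative 3 | (5R,6R)-5-(benzoyloxy)-6-[(triisopropylsilyl)oxy]cyclohexa-1,3-diene-1-carbaldehyde | O=CC1=CC=C[C@@H](OC(=O)c2ccccc2)[C@@H]1O[Si](C(C)C)(C(C)C)C(C)C
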